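The constants were set for the occasion; what happens was integrated by code.

Slowness was the subject of the meeting: Q must dissolve out of D before it can become L, and J meanwhile turns into G, so the question was how much L each dose of J makes.

    Q + J → L + J, rate k1*[Q]*[J]/(1 + ([Q]/Km1) + ([L]/Kp1)) (Km1 = 0.0522 M, Kp1 = 0.0710 M, k1 = 10400 L mol⁻¹ s⁻¹)
    J → G (k2 = 0.250 min⁻¹)
    D ⇌ Q, rate k3*(cs3 - [Q]) while solid is left; crystals form when [Q] > cs3 (cs3 = 46 mM, k3 = 0.794 min⁻¹)

common to all: D 0.10 M; time 1.5 h
- Tuesday's: J 0.80 µM
- Monday's: J 1.2 µM
- Sunday's: J 2.0 µM
- Wednesday's: J 3.0 µM
- Friday's: J 5.0 µM

- amount of L at the end, in percent of the D charged for Tuesday's, Monday's, Sunday's, Wednesday's, Friday's, in this order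
- how that number moves from the first to the last of them (rises, then falls / hardly changes / rises all the way / falls all the way / falls, then rises)

- solid, in amounts per volume of the solution: D
- at the start none of D is in solution
- "hardly changes" means that all values lie within two and a half points (for a concentration: within two and a half percent of the largest)
- run time (Tuesday's): 1.5 h

One member began with the run time of 1.5 h. I replied that J lasts 4.00 min on average, far shorter than that run time, so the time that counts is the life of J. A second member objected that J is already dying while the solution fills. I agreed: filling takes about 1.26 min, which is shorter than that life but not negligible. Weighted by living J, dissolved Q averages 76.1 % of its solubility of 46 mM.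

Rate constant times dose times J's life times that averaged Q gives 69.9 mM for Tuesday's dose of 0.80 µM. I proposed to carry this number, the reach of a dose, meaning the L it could make in its lifetime with no brake.

A third member raised the brake in the rate law. I answered that, with Q at solubility, each unit of L costs 1.88 units of reach, and the cost climbs as L gathers. Added up, making L costs 1.88 times L, plus L squared over 2 times 0.0710 M. Setting that cost equal to the reach, I committed to 33.0 % of the charge for Tuesday's flask.

The crossing is the emptying of the solid. That needs 54.0 mM of L, at a price of 122 mM. Tuesday's reach is below this price, so I expected solid left there. Sunday's reach of 175 mM is above it, so I expected none left there.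

The forecast gave 33 %, 47 %, 70 %, 85 % and 96 %, a row that rises all the way, on the ground that “each run's yield is set by its total enzyme exposure, which scales with the dose”.

The flasks give 33.2 %, 46.1 %, 66.6 %, 81.8 % and 94.6 %, so the row rises all the way. In Tuesday's flask D went into solution and Q went to L together, with midpoints at 1.87 min and 0.0567 h, and conversion had 99 % of its turnover behind it at 0.300 h. By 0.750 h J stood at 0 % of its charge in Tuesday's flask, whose reach is 69.9 mM, with L at 33.2 % and solid D at 20.8 % of the D charged. Monday's dose has a reach of 105 mM, below the price of 122 mM, which gives 47.3 % against a reading of 46.1 %, with solid D at 7.87 %.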